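**Strategy.** The five-membered ring is read as a 4-oxygenated cyclopentanone. The carbinol carbon C(OH)(iPr) is the former carbonyl, the ring-fusion CH is its α-carbon, the methyl-bearing quaternary fusion carbon is its β-carbon, and the CH–OAc carbon is a purchased γ-stereocentre. In one pot, Me2CuLi adds methyl to the β-carbon of (R)-4-silyloxy-3-(3-methylbut-3-enyl)cyclopentenone and the enolate is trapped by acrolein. This forms the C–CH3 and CH–CH(O) bonds and sets three contiguous stereocentres by substrate control. The same carbonyl later accepts the isopropyl group. Metathesis of the butenyl and vinyl arms closes the seven-membered ring, and allylic oxidation supplies its ketone.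

Key step: step 3

Remark on numbering: cyclopentanones are numbered C1 (carbonyl), C2 (aldol carbon), C3 (quaternary carbon), C4 (silyloxy carbon), C5. Hydroazulenes use azulene numbering: C1 = oxygenated CH of the five-membered ring, C3 = isopropyl carbinol, C3a = ring-fusion CH, C4 = oxygenated CH of the seven-membered ring, C6 = methyl-bearing alkene carbon, C8a = methyl-bearing fusion carbon.

Assumption: alcohol 21 is carried on as a mixture of C7 epimers, because that centre becomes the ketone in step 10.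

Step 1
Reactants: 1 (R)-4-(tert-butyldimethylsilyloxy)cyclopent-2-en-1-one; 2 4-bromo-2-methylbut-1-ene
Product: 4 (3R,4R)-4-(tert-butyldimethylsilyloxy)-3-(3-methylbut-3-en-1-yl)-1-(trimethylsilyloxy)cyclopent-1-ene (3,4-trans), via (3-methylbut-3-en-1-yl)magnesium bromide 3 (not isolated)
Conditions: 2, Mg, THF; then CuBr·SMe2 (10 mol %), Me3SiCl, HMPA, THF, −78 °C, add 1; Et3N, pentane work-up, crude 4 used directly
Reagents that add atoms: chlorotrimethylsilane, C[Si](C)(C)Cl
Why: Copper-catalysed, Me3SiCl-accelerated 1,4-addition of a Grignard reagent should place the chain on C3 anti to the C4 silyloxy group and trap the regiodefined enolate as its silyl enol ether before it can equilibrate and expel the silyloxy group; the new C3 centre is erased again in step 2.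

Step 2
Reactants: 4 (3R,4R)-4-(tert-butyldimethylsilyloxy)-3-(3-methylbut-3-en-1-yl)-1-(trimethylsilyloxy)cyclopent-1-ene
Product: 6 (R)-4-(tert-butyldimethylsilyloxy)-3-(3-methylbut-3-en-1-yl)cyclopent-2-en-1-one, via α-phenylselanyl ketone 5 (not isolated)
Conditions: PhSeCl, CH2Cl2, −78 °C; then H2O2 (30 % aq.), pyridine, CH2Cl2, 0 °C → rt
Reagents that add atoms: none
Why: Selenenylation of the silyl enol ether at C2 (anti to the C3 chain) followed by selenoxide syn-elimination across C2–C3, the only position with a β-hydrogen, should restore the enone with the chain on the β-carbon and C4 untouched; this is preferred to a Saegusa–Ito dehydrogenation with Pd(OAc)2 because a palladium enolate could cyclise onto the pendant alkene.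

Step 3
Reactants: 6 (R)-4-(tert-butyldimethylsilyloxy)-3-(3-methylbut-3-en-1-yl)cyclopent-2-en-1-one; 7 methyllithium; 8 acrolein
Product: 12 (2R,3S,4R)-4-(tert-butyldimethylsilyloxy)-2-[(1R)-1-hydroxyprop-2-en-1-yl]-3-methyl-3-(3-methylbut-3-en-1-yl)cyclopentan-1-one, via lithium dimethylcuprate 9 (not isolated), via lithium enolate 10 (not isolated), via chlorozinc enolate 11 (not isolated)
Conditions: 7 (2 equiv per Cu), CuI, Et2O, 0 °C; add 6, −78 → −20 °C; ZnCl2 (Et2O), −78 °C; 8 (freshly distilled), −78 °C; aq. NH4Cl at −78 °C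
Reagents that add atoms: none
Why: Me2CuLi transfers methyl to the β-carbon C3 of enone 6 (copper π-complex, then reductive elimination) and gives only the C1=C2 lithium enolate 10, which after transmetalation to zinc adds to the carbonyl of acrolein through a closed six-membered Zimmerman–Traxler transition state. The closest known reaction type is the conjugate addition–aldol three-component coupling on 4-silyloxycyclopentenones used for prostaglandins, here forming a quaternary β-carbon. No ring is closed in this step; the C3–CH3 bond and the C2–CH(OH) bond are formed, and the seven-membered ring follows in step 6. The quaternary C3 is controlled by the C4 silyloxy group (methyl enters anti to it), C2 by the new quaternary centre and the silyloxy group (acrolein approaches the face carrying the small methyl, opposite the butenyl chain), and the carbinol carbon by the ring-locked E geometry of the enolate, which leads to the anti aldol. The step needs 1,4- over 1,2-addition of the methyl group, no enolate equilibration toward C5 (which would eliminate the silyloxy group) and 1,2-addition to acrolein; the soft cuprate, the low temperature and the hard zinc enolate should secure these.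

Step 4
Reactants: 12 (2R,3S,4R)-4-(tert-butyldimethylsilyloxy)-2-[(1R)-1-hydroxyprop-2-en-1-yl]-3-methyl-3-(3-methylbut-3-en-1-yl)cyclopentan-1-one
Product: 13 (2R,3S,4R)-4-(tert-butyldimethylsilyloxy)-3-methyl-3-(3-methylbut-3-en-1-yl)-2-[(1R)-1-(triethylsilyloxy)prop-2-en-1-yl]cyclopentan-1-one
Conditions: TESOTf, 2,6-lutidine, CH2Cl2, −78 °C
Reagents that add atoms: triethylsilyl trifluoromethanesulfonate, CC[Si](CC)(CC)OS(=O)(=O)C(F)(F)F
Why: Silylation of the secondary aldol hydroxyl with a silyl triflate and a hindered base is fast and non-enolising at −78 °C, so the β-hydroxy ketone is capped before retro-aldol or C2 epimerisation can occur; no stereocentre changes.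

Step 5
Reactants: 13 (2R,3S,4R)-4-(tert-butyldimethylsilyloxy)-3-methyl-3-(3-methylbut-3-en-1-yl)-2-[(1R)-1-(triethylsilyloxy)prop-2-en-1-yl]cyclopentan-1-one; 14 isopropylmagnesium chloride
Product: 16 (1S,2R,3S,4R)-4-(tert-butyldimethylsilyloxy)-3-methyl-3-(3-methylbut-3-en-1-yl)-1-(propan-2-yl)-2-[(1R)-1-(triethylsilyloxy)prop-2-en-1-yl]cyclopentan-1-ol, via isopropylcerium dichloride 15 (not isolated)
Conditions: CeCl3 (anhydrous), THF, 14, −78 °C; then 13, −78 → −30 °C; aq. NH4Cl
Reagents that add atoms: none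
Why: Organocerium 1,2-addition: the weakly basic isopropylcerium reagent should add to the hindered, enolisable ketone without reduction or enolisation (either enolate could expel a β-silyloxy group), attacking the carbonyl face anti to the bulky C2 side chain so that the isopropyl group ends trans and the new hydroxyl cis to that chain (1S).

Step 6
Reactants: 16 (1S,2R,3S,4R)-4-(tert-butyldimethylsilyloxy)-3-methyl-3-(3-methylbut-3-en-1-yl)-1-(propan-2-yl)-2-[(1R)-1-(triethylsilyloxy)prop-2-en-1-yl]cyclopentan-1-ol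
Product: 17 (1R,3S,3aR,4R,8aS)-1-(tert-butyldimethylsilyloxy)-6,8a-dimethyl-3-(propan-2-yl)-4-(triethylsilyloxy)-1,2,3,3a,4,7,8,8a-octahydroazulen-3-ol
Conditions: second-generation Grubbs catalyst (5–10 mol %), CH2Cl2 (0.005 M), 40 °C
Reagents that add atoms: none
Why: Ring-closing olefin metathesis between the vinyl group and the 1,1-disubstituted alkene, held trans on adjacent ring carbons, should close the seven-membered ring as the trisubstituted cycloalkene (trans-fused) with loss of ethylene; the free tertiary alcohol and both silyl ethers are tolerated and no stereocentre is touched.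

Step 7
Reactants: 17 (1R,3S,3aR,4R,8aS)-1-(tert-butyldimethylsilyloxy)-6,8a-dimethyl-3-(propan-2-yl)-4-(triethylsilyloxy)-1,2,3,3a,4,7,8,8a-octahydroazulen-3-ol
Product: 18 (1R,3S,3aR,4R,8aS)-1-(tert-butyldimethylsilyloxy)-6,8a-dimethyl-3-(propan-2-yl)-1,2,3,3a,4,7,8,8a-octahydroazulene-3,4-diol
Conditions: PPTS (cat.), MeOH/CH2Cl2, 0 °C
Reagents that add atoms: none
Why: Mild acid-catalysed methanolysis cleaves a triethylsilyl ether much faster than the secondary tert-butyldimethylsilyl ether, so only the allylic C4 hydroxyl should be set free.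

Step 8
Reactants: 18 (1R,3S,3aR,4R,8aS)-1-(tert-butyldimethylsilyloxy)-6,8a-dimethyl-3-(propan-2-yl)-1,2,3,3a,4,7,8,8a-octahydroazulene-3,4-diol; 19 4-acetoxybenzoic acid
Product: 20 (1R,3S,3aR,4R,8aS)-1-(tert-butyldimethylsilyloxy)-3-hydroxy-6,8a-dimethyl-3-(propan-2-yl)-1,2,3,3a,4,7,8,8a-octahydroazulen-4-yl 4-acetoxybenzoate
Conditions: 19, DCC, DMAP (cat.), CH2Cl2, 0 °C → rt
Reagents that add atoms: none
Why: Steglich esterification (carbodiimide activation, DMAP acyl transfer) should acylate the secondary allylic alcohol with retention at C4, while the tertiary isopropyl carbinol is too hindered to react.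

Step 9
Reactants: 20 (1R,3S,3aR,4R,8aS)-1-(tert-butyldimethylsilyloxy)-3-hydroxy-6,8a-dimethyl-3-(propan-2-yl)-1,2,3,3a,4,7,8,8a-octahydroazulen-4-yl 4-acetoxybenzoate
Product: 21 (1R,3S,3aR,4R,8aS)-1-(tert-butyldimethylsilyloxy)-3,7-dihydroxy-6,8a-dimethyl-3-(propan-2-yl)-1,2,3,3a,4,7,8,8a-octahydroazulen-4-yl 4-acetoxybenzoate (C7 epimers)
Conditions: SeO2 (0.5 equiv), t-BuOOH (anhydrous, 3 equiv), CH2Cl2, rt
Reagents that add atoms: tert-butyl hydroperoxide, CC(C)(C)OO (net oxygen source; the oxygen is passed on through SeO2, O=[Se]=O)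
Why: Riley-type allylic oxidation (ene reaction, then [2,3]-sigmatropic shift) follows the established preference for the more substituted end of a trisubstituted alkene, CH2 over CH3 and ring over side chain, and should therefore hydroxylate the ring methylene C7 next to C6 with the double bond back in place.

Step 10
Reactants: 21 (1R,3S,3aR,4R,8aS)-1-(tert-butyldimethylsilyloxy)-3,7-dihydroxy-6,8a-dimethyl-3-(propan-2-yl)-1,2,3,3a,4,7,8,8a-octahydroazulen-4-yl 4-acetoxybenzoate
Product: 22 (1R,3S,3aR,4R,8aS)-1-(tert-butyldimethylsilyloxy)-3-hydroxy-6,8a-dimethyl-7-oxo-3-(propan-2-yl)-1,2,3,3a,4,7,8,8a-octahydroazulen-4-yl 4-acetoxybenzoate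
Conditions: Dess–Martin periodinane, NaHCO3, CH2Cl2, 0 °C → rt
Reagents that add atoms: none
Why: Dess–Martin oxidation should convert both epimers of the secondary allylic alcohol to the conjugated enone under buffered conditions that leave the tertiary alcohol, the esters and the silyl ether untouched.

Step 11
Reactants: 22 (1R,3S,3aR,4R,8aS)-1-(tert-butyldimethylsilyloxy)-3-hydroxy-6,8a-dimethyl-7-oxo-3-(propan-2-yl)-1,2,3,3a,4,7,8,8a-octahydroazulen-4-yl 4-acetoxybenzoate
Product: 23 (1R,3S,3aR,4R,8aS)-1,3-dihydroxy-6,8a-dimethyl-7-oxo-3-(propan-2-yl)-1,2,3,3a,4,7,8,8a-octahydroazulen-4-yl 4-acetoxybenzoate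
Conditions: HF·pyridine, THF, 0 °C → rt
Reagents that add atoms: none
Why: Acidic fluoride desilylation should remove the remaining silyl ether without the basic conditions that would endanger the aryl acetate or promote acyl migration.

Step 12
Reactants: 23 (1R,3S,3aR,4R,8aS)-1,3-dihydroxy-6,8a-dimethyl-7-oxo-3-(propan-2-yl)-1,2,3,3a,4,7,8,8a-octahydroazulen-4-yl 4-acetoxybenzoate
Product: 24 (1R,3S,3aR,4R,8aS)-1-acetoxy-3-hydroxy-6,8a-dimethyl-7-oxo-3-(propan-2-yl)-1,2,3,3a,4,7,8,8a-octahydroazulen-4-yl 4-acetoxybenzoate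
Conditions: Ac2O, pyridine, DMAP (cat.), CH2Cl2, 0 °C → rt
Reagents that add atoms: acetic anhydride, CC(=O)OC(C)=O
Why: Nucleophile-catalysed acetylation should esterify the secondary C1 hydroxyl with retention, while the tertiary C3 hydroxyl, flanked by the isopropyl group and the ring fusion, stays free.

Step 13
Reactants: 24 (1R,3S,3aR,4R,8aS)-1-acetoxy-3-hydroxy-6,8a-dimethyl-7-oxo-3-(propan-2-yl)-1,2,3,3a,4,7,8,8a-octahydroazulen-4-yl 4-acetoxybenzoate
Product: 25 (1R,3S,3aR,4R,8aS)-1-acetoxy-3-hydroxy-6,8a-dimethyl-7-oxo-3-(propan-2-yl)-1,2,3,3a,4,7,8,8a-octahydroazulen-4-yl 4-hydroxybenzoate (CNP0087181.6)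
Conditions: NH4OAc, MeOH/H2O (4:1), rt
Reagents that add atoms: none
Why: Near-neutral solvolysis with ammonium acetate cleaves aryl acetates, whose phenoxide is a good leaving group, much faster than alkyl acetates or benzoates, so only the phenol should be unmasked.

**Compound list**

1 | (R)-4-(tert-butyldimethylsilyloxy)cyclopent-2-en-1-one | CC(C)(C)[Si](C)(C)O[C@@H]1CC(=O)C=C1 | starting material
2 | 4-bromo-2-methylbut-1-ene | C=C(C)CCBr | starting material
3 | (3-methylbut-3-en-1-yl)magnesium bromide | C=C(C)CC[Mg]Br | intermediate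
4 | (3R,4R)-4-(tert-butyldimethylsilyloxy)-3-(3-methylbut-3-en-1-yl)-1-(trimethylsilyloxy)cyclopent-1-ene | CC(C)(C)[Si](C)(C)O[C@@H]1CC(O[Si](C)(C)C)=C[C@H]1CCC(C)=C | intermediate
5 | (2R,3S,4R)-4-(tert-butyldimethylsilyloxy)-3-(3-methylbut-3-en-1-yl)-2-(phenylselanyl)cyclopentan-1-one (2,3-trans, 3,4-trans) | CC(C)(C)[Si](C)(C)O[C@@H]1CC(=O)[C@H]([Se]c2ccccc2)[C@H]1CCC(C)=C | intermediate
6 | (R)-4-(tert-butyldimethylsilyloxy)-3-(3-methylbut-3-en-1-yl)cyclopent-2-en-1-one | CC(C)(C)[Si](C)(C)O[C@@H]1CC(=O)C=C1CCC(C)=C | intermediate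
7 | methyllithium | [Li]C | starting material
8 | acrolein | C=CC=O | starting material
9 | lithium dimethylcuprate | [Li+].C[Cu-]C | intermediate
10 | lithium (3S,4R)-4-(tert-butyldimethylsilyloxy)-3-methyl-3-(3-methylbut-3-en-1-yl)cyclopent-1-en-1-olate | CC(C)(C)[Si](C)(C)O[C@@H]1CC(O[Li])=C[C@]1(C)CCC(C)=C | intermediate
11 | chlorozinc (3S,4R)-4-(tert-butyldimethylsilyloxy)-3-methyl-3-(3-methylbut-3-en-1-yl)cyclopent-1-en-1-olate | CC(C)(C)[Si](C)(C)O[C@@H]1CC(O[Zn]Cl)=C[C@]1(C)CCC(C)=C | intermediate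
12 | (2R,3S,4R)-4-(tert-butyldimethylsilyloxy)-2-[(1R)-1-hydroxyprop-2-en-1-yl]-3-methyl-3-(3-methylbut-3-en-1-yl)cyclopentan-1-one | CC(C)(C)[Si](C)(C)O[C@@H]1CC(=O)[C@@H]([C@H](O)C=C)[C@]1(C)CCC(C)=C | intermediate
13 | (2R,3S,4R)-4-(tert-butyldimethylsilyloxy)-3-methyl-3-(3-methylbut-3-en-1-yl)-2-[(1R)-1-(triethylsilyloxy)prop-2-en-1-yl]cyclopentan-1-one | CC(C)(C)[Si](C)(C)O[C@@H]1CC(=O)[C@@H]([C@H](O[Si](CC)(CC)CC)C=C)[C@]1(C)CCC(C)=C | intermediate
14 | isopropylmagnesium chloride | CC(C)[Mg]Cl | starting material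
15 | isopropylcerium dichloride | CC(C)[Ce](Cl)Cl | intermediate
16 | (1S,2R,3S,4R)-4-(tert-butyldimethylsilyloxy)-3-methyl-3-(3-methylbut-3-en-1-yl)-1-(propan-2-yl)-2-[(1R)-1-(triethylsilyloxy)prop-2-en-1-yl]cyclopentan-1-ol | CC(C)(C)[Si](C)(C)O[C@@H]1C[C@](O)(C(C)C)[C@@H]([C@H](O[Si](CC)(CC)CC)C=C)[C@]1(C)CCC(C)=C | intermediate
17 | (1R,3S,3aR,4R,8aS)-1-(tert-butyldimethylsilyloxy)-6,8a-dimethyl-3-(propan-2-yl)-4-(triethylsilyloxy)-1,2,3,3a,4,7,8,8a-octahydroazulen-3-ol | CC(C)(C)[Si](C)(C)O[C@@H]1C[C@](O)(C(C)C)[C@H]2[C@H](O[Si](CC)(CC)CC)C=C(C)CC[C@]12C | intermediate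
18 | (1R,3S,3aR,4R,8aS)-1-(tert-butyldimethylsilyloxy)-6,8a-dimethyl-3-(propan-2-yl)-1,2,3,3a,4,7,8,8a-octahydroazulene-3,4-diol | CC(C)(C)[Si](C)(C)O[C@@H]1C[C@](O)(C(C)C)[C@H]2[C@H](O)C=C(C)CC[C@]12C | intermediate
19 | 4-acetoxybenzoic acid | CC(=O)Oc1ccc(cc1)C(O)=O | starting material
20 | (1R,3S,3aR,4R,8aS)-1-(tert-butyldimethylsilyloxy)-3-hydroxy-6,8a-dimethyl-3-(propan-2-yl)-1,2,3,3a,4,7,8,8a-octahydroazulen-4-yl 4-acetoxybenzoate | CC(C)(C)[Si](C)(C)O[C@@H]1C[C@](O)(C(C)C)[C@H]2[C@H](OC(=O)c3ccc(OC(C)=O)cc3)C=C(C)CC[C@]12C | intermediate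
21 | (1R,3S,3aR,4R,8aS)-1-(tert-butyldimethylsilyloxy)-3,7-dihydroxy-6,8a-dimethyl-3-(propan-2-yl)-1,2,3,3a,4,7,8,8a-octahydroazulen-4-yl 4-acetoxybenzoate (C7 epimers) | CC(C)(C)[Si](C)(C)O[C@@H]1C[C@](O)(C(C)C)[C@H]2[C@H](OC(=O)c3ccc(OC(C)=O)cc3)C=C(C)C(O)C[C@]12C | intermediate
22 | (1R,3S,3aR,4R,8aS)-1-(tert-butyldimethylsilyloxy)-3-hydroxy-6,8a-dimethyl-7-oxo-3-(propan-2-yl)-1,2,3,3a,4,7,8,8a-octahydroazulen-4-yl 4-acetoxybenzoate | CC(C)(C)[Si](C)(C)O[C@@H]1C[C@](O)(C(C)C)[C@H]2[C@H](OC(=O)c3ccc(OC(C)=O)cc3)C=C(C)C(=O)C[C@]12C | intermediate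
23 | (1R,3S,3aR,4R,8aS)-1,3-dihydroxy-6,8a-dimethyl-7-oxo-3-(propan-2-yl)-1,2,3,3a,4,7,8,8a-octahydroazulen-4-yl 4-acetoxybenzoate | O[C@@H]1C[C@](O)(C(C)C)[C@H]2[C@H](OC(=O)c3ccc(OC(C)=O)cc3)C=C(C)C(=O)C[C@]12C | intermediate
24 | (1R,3S,3aR,4R,8aS)-1-acetoxy-3-hydroxy-6,8a-dimethyl-7-oxo-3-(propan-2-yl)-1,2,3,3a,4,7,8,8a-octahydroazulen-4-yl 4-acetoxybenzoate | CC(=O)O[C@@H]1C[C@](O)(C(C)C)[C@H]2[C@H](OC(=O)c3ccc(OC(C)=O)cc3)C=C(C)C(=O)C[C@]12C | intermediate
25 | (1R,3S,3aR,4R,8aS)-1-acetoxy-3-hydroxy-6,8a-dimethyl-7-oxo-3-(propan-2-yl)-1,2,3,3a,4,7,8,8a-octahydroazulen-4-yl 4-hydroxybenzoate (CNP0087181.6) | CC(=O)O[C@@H]1C[C@](O)(C(C)C)[C@H]2[C@H](OC(=O)c3ccc(O)cc3)C=C(C)C(=O)C[C@]12C | target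

**Step count.** Total: 13 steps. Longest linear sequence: 13 steps (1 to 25).

**Steps most likely to fail**

1. Step 3 (cuprate addition with aldol trapping). Methyl transfer to the fully substituted β-carbon next to the silyloxy-bearing carbon may be slow. The enolate could then equilibrate toward C5 and lose the silyloxy group, and copper species and excess cuprate could consume acrolein or erode the aldol selectivity. The fallback sets out from 6 and returns at 12, and it separates the two bond formations. Me2CuLi with Me3SiCl and Et3N in THF at −78 °C accelerates the 1,4-addition and captures the enolate as it forms, and should give the isolable (3S,4R)-4-(tert-butyldimethylsilyloxy)-3-methyl-3-(3-methylbut-3-en-1-yl)-1-(trimethylsilyloxy)cyclopent-1-ene F1. MeLi in THF at 0 °C then regenerates the copper-free lithium enolate 10. ZnCl2 followed by acrolein at −78 °C completes the aldol to 12.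

2. Step 5 (isopropyl addition). Facial selectivity at the carbonyl may be poor, because the C2 side chain and the C3 methyl lie on one face and the butenyl chain and the silyloxy group on the other. The branched reagent may also reduce or enolise the ketone. The fallback sets out from 13 and returns at 17, and it closes the ring first. Metathesis of 13 with the second-generation Grubbs catalyst (CH2Cl2, 40 °C) should give the trans-fused ketone (1R,3aR,4R,8aS)-1-(tert-butyldimethylsilyloxy)-6,8a-dimethyl-4-(triethylsilyloxy)-2,3a,4,7,8,8a-hexahydroazulen-3(1H)-one F2. In F2 both side chains are tied back in the ring and the axial angular methyl shields the upper face. Addition of iPrMgCl/CeCl3 from the face opposite the angular methyl should then give 17 directly.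

3. Step 9 (allylic oxidation). The ene reaction may attack the vinylic methyl instead of the ring methylene. Conversion may also stall, because the alkene is hindered and deactivated by the neighbouring aroyloxy group. The fallback sets out from 16 and returns at 22, and it installs the oxygen before ring closure.
   - SeO2/t-BuOOH on the 1,1-disubstituted alkene of 16, where CH2 is oxidised in preference to CH3, should give (1S,2R,3S,4R)-4-(tert-butyldimethylsilyloxy)-3-(2-hydroxy-3-methylbut-3-en-1-yl)-3-methyl-1-(propan-2-yl)-2-[(1R)-1-(triethylsilyloxy)prop-2-en-1-yl]cyclopentan-1-ol F3 as side-chain carbinol epimers.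
   - Dess–Martin periodinane should convert both epimers into the isopropenyl ketone (1S,2R,3S,4R)-4-(tert-butyldimethylsilyloxy)-3-methyl-3-(3-methyl-2-oxobut-3-en-1-yl)-1-(propan-2-yl)-2-[(1R)-1-(triethylsilyloxy)prop-2-en-1-yl]cyclopentan-1-ol F4.
   - Ring-closing metathesis (second-generation Grubbs catalyst, toluene, 80 °C) should close the α-methyl cycloheptenone (1R,3S,3aR,4R,8aS)-1-(tert-butyldimethylsilyloxy)-3-hydroxy-6,8a-dimethyl-3-(propan-2-yl)-4-(triethylsilyloxy)-2,3,3a,4,8,8a-hexahydroazulen-7(1H)-one F5.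
   - PPTS in MeOH should free the allylic alcohol to give (1R,3S,3aR,4R,8aS)-1-(tert-butyldimethylsilyloxy)-3,4-dihydroxy-6,8a-dimethyl-3-(propan-2-yl)-2,3,3a,4,8,8a-hexahydroazulen-7(1H)-one F6.
   - Steglich esterification of F6 with 19 (DCC, DMAP) should give 22.

**Further compounds**

F1 | step 3 | (3S,4R)-4-(tert-butyldimethylsilyloxy)-3-methyl-3-(3-methylbut-3-en-1-yl)-1-(trimethylsilyloxy)cyclopent-1-ene | CC(C)(C)[Si](C)(C)O[C@@H]1CC(O[Si](C)(C)C)=C[C@]1(C)CCC(C)=C
F2 | step 5 | (1R,3aR,4R,8aS)-1-(tert-butyldimethylsilyloxy)-6,8a-dimethyl-4-(triethylsilyloxy)-2,3a,4,7,8,8a-hexahydroazulen-3(1H)-one | CC(C)(C)[Si](C)(C)O[C@@H]1CC(=O)[C@H]2[C@H](O[Si](CC)(CC)CC)C=C(C)CC[C@]12C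
F3 | step 9 | (1S,2R,3S,4R)-4-(tert-butyldimethylsilyloxy)-3-(2-hydroxy-3-methylbut-3-en-1-yl)-3-methyl-1-(propan-2-yl)-2-[(1R)-1-(triethylsilyloxy)prop-2-en-1-yl]cyclopentan-1-ol (side-chain carbinol epimers) | CC(C)(C)[Si](C)(C)O[C@@H]1C[C@](O)(C(C)C)[C@@H]([C@H](O[Si](CC)(CC)CC)C=C)[C@]1(C)CC(O)C(C)=C
F4 | step 9 | (1S,2R,3S,4R)-4-(tert-butyldimethylsilyloxy)-3-methyl-3-(3-methyl-2-oxobut-3-en-1-yl)-1-(propan-2-yl)-2-[(1R)-1-(triethylsilyloxy)prop-2-en-1-yl]cyclopentan-1-ol | CC(C)(C)[Si](C)(C)O[C@@H]1C[C@](O)(C(C)C)[C@@H]([C@H](O[Si](CC)(CC)CC)C=C)[C@]1(C)CC(=O)C(C)=C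
F5 | step 9 | (1R,3S,3aR,4R,8aS)-1-(tert-butyldimethylsilyloxy)-3-hydroxy-6,8a-dimethyl-3-(propan-2-yl)-4-(triethylsilyloxy)-2,3,3a,4,8,8a-hexahydroazulen-7(1H)-one | CC(C)(C)[Si](C)(C)O[C@@H]1C[C@](O)(C(C)C)[C@H]2[C@H](O[Si](CC)(CC)CC)C=C(C)C(=O)C[C@]12C
F6 | step 9 | (1R,3S,3aR,4R,8aS)-1-(tert-butyldimethylsilyloxy)-3,4-dihydroxy-6,8a-dimethyl-3-(propan-2-yl)-2,3,3a,4,8,8a-hexahydroazulen-7(1H)-one | CC(C)(C)[Si](C)(C)O[C@@H]1C[C@](O)(C(C)C)[C@H]2[C@H](O)C=C(C)C(=O)C[C@]12C
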